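One question stands here: how much idle adduct the flask holds at 4.0 h, 20 h and 3.0 d, with electrophile and nucleophile charged equal.

| flask | electrophile | nucleophile | free base | remark | time |
|---|---|---|---|---|---|
| east | 0.26 M | 0.13 M | 0.78 M | run made earlier |  |
| north-east | 0.26 M | 0.52 M | 0.78 M | run made earlier |  |
| south-west | 0.13 M | 0.26 M | 0.78 M | run made earlier |  |
| flask | 0.26 M | 0.260 M | 0.780 M |  | 3.0 d |

| run | time / d | idle adduct / % | product / % | electrophile / % |
|---|---|---|---|---|
| east | 0.417 | 7.9 | 40.5 | 59.6 |
| east | 0.833 | 5.8 | 43.1 | 55.7 |
| east | 1.25 | 2.3 | 47.9 | 55.0 |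
| east | 1.67 | 2.8 | 47.1 | 51.9 |
| east | 2.00 | 0 | 48.1 | 51.1 |
| east | 2.50 | 0.5 | 48.8 | 50.1 |
| east | 3.00 | 1.0 | 51.3 | 51.2 |
| north-east | 0.167 | 75.6 | 89.5 | 10.0 |
| north-east | 0.500 | 79.2 | 97.5 | 1.3 |
| north-east | 0.833 | 78.8 | 100.4 | 0.8 |
| north-east | 1.25 | 78.9 | 100.0 | 0 |
| north-east | 1.67 | 80.1 | 100.3 | 0.2 |
| north-east | 2.50 | 79.1 | 99.8 | 1.1 |
| north-east | 3.00 | 80.3 | 99.5 | 0.6 |
| south-west | 0.625 | 72.5 | 98.1 | 1.8 |
| south-west | 1.25 | 71.8 | 98.6 | 0 |
| south-west | 1.67 | 72.2 | 99.4 | 0 |
| south-west | 2.50 | 71.9 | 100.9 | 0 |
| south-west | 3.00 | 73.7 | 100.0 | 0 |

(standard deviation of a reading: 1 percentage point)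

- amount of idle adduct in percent of the electrophile charged, at 4.0 h, 20 h and 3.0 d

- amounts and yields of product count idle adduct too

The runs give one number worth carrying. The last 3 readings of the north-east run stand level, with mean adduct 79.8% and mean product 99.9%, adduct counted in it. So c(free product) reads 0.0521 M, and c(nucleophile), the charge less what product and adduct took, reads 0.0528 M.

The holding constant, c(adduct) divided by c(free product) and by c(nucleophile), then reads 75.5 /M. The ratio of adduct to free product is this constant times c(nucleophile), so in decimal logarithms the ratio falls one for one with c(nucleophile), and the two forms are equal at 0.0132 M.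

In the south-west run, with nucleophile charged at twice the electrophile and electrophile reading 0% at 3.00 d, the balance makes free product equal to free nucleophile. The constant then gives 72.8% adduct, and the mean reading is 72.4%.

Two views part over the flask. The first calls the adduct a passing thing: in the east run it reads 7.9% at 0.417 d and 1.0% at 3.00 d, so the flask should end near that figure.

The second answers that the east run ends with electrophile at 51.2%, more than the adduct, and that nucleophile is the limiting reagent of that run. In the flask, with equal charges and counting the forms these runs name, the electrophile left equals free nucleophile plus adduct, so the adduct falls with the electrophile left. I side with the second view.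

The forecast is that side's number: 34%, 22% and 12%, the adduct being held to “then drains slowly as it feeds” nucleophile to the remaining electrophile.

The flask gives 34.5%, 22.7% and 12.5%, so the forecast stands. The first view keeps the east run, which differs from the flask in its nucleophile charge, at half the electrophile, and reads 1.0% adduct at 3.00 d; that charge is what would have to change for the forecast's 12% to be wrong. At 3.00 d the flask holds nucleophile at 0.918% of its charge, which is 0.00239 M, and product at 86.5%, adduct counted. The constant makes the ratio 0.180, which puts 13.2% of the charge in adduct, and the flask holds 12.5%.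

    electrophile + nucleophile → acid set free + product (k = 9.20 × 10⁻⁴ /M/s)
    nucleophile + acid set free ⇌ protonated nucleophile, settled at all times (K = 410 /M)
    acid set free + free base ⇌ salt of the base, settled at all times (K = 18000 /M)
    nucleophile + product ⇌ idle adduct, settled at all times (K = 71.0 /M)
    acid set free → by-product carried off (k = 3.40 × 10⁻⁵ /s)

The numbers in the tables are simulated with made-up constants, noise included.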